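The tetrahydrofuran ring (O1, C2–C5) is cut at O1–C2 and C2–C3. Because O1 and C3 flank one benzylic carbon (C2) and the C4–C5 edge can be masked as an enol ether, the ring divides into a one-carbon unit, a benzylic ylide of (2R,5R)-2,5-dimethylthiolane, and a four-atom unit, C3–C4–C5–O1 of a cis-ene-1,4-dione whose other carbonyl becomes the C3 aroyl group. Conjugate addition at C3 and ring closure through the enolate oxygen then deliver the 2,3-trans dihydrofuran in one operation. The precursor is a benzyl-protected (Z)-ene-dione carrying an (S)-silyloxy(aryl)methyl group on C4, obtained by singlet-oxygen opening of a 3-substituted 2,5-diarylfuran.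

Key step: step 12

Remarks on the chemistry:
- Target numbering (O1, C2 4-hydroxyphenyl, C3 aroyl, C4 hydroxybenzyl, C5 2,4-dihydroxyphenyl) is used for all precursors.
- The oxygen-bearing side-chain carbon is (S) in 9–12 and 20, because the unsaturated C4 branch outranks the aryl group. It becomes (R) in 21–23 with no change in space; the silyl group makes C4 formally (S) in 21.
- In 20 the silyloxy carbon is allylic to the enol ether and p-alkoxybenzylic, so acid would ionise it. C4=C5 is therefore reduced by neutral hydrogenation, which calls for benzyl and not allyl ethers on the phenols.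
- The furan C3 substituent is built in through an ester, because electrophilic substitution of the diarylfuran would be diverted to the resorcinol-type rings.
- Compounds 1, 7 (THF solution), 13 and 16 are taken as catalogue items.

Step 1
Reactants: 1 1-[2,4-bis(benzyloxy)phenyl]ethanone
Product: 2 ethyl 3-[2,4-bis(benzyloxy)phenyl]-3-oxopropanoate
Conditions: NaH, (EtO)2CO, toluene, 80 °C; then aq. HCl
Reagents that add atoms: diethyl carbonate, CCOC(=O)OCC
Why: Crossed Claisen condensation of the methyl ketone enolate with the non-enolisable carbonate, driven by deprotonation of the β-keto ester formed; aryl benzyl ethers are inert to NaH.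

Step 2
Reactants: 1 1-[2,4-bis(benzyloxy)phenyl]ethanone
Product: 3 2-bromo-1-[2,4-bis(benzyloxy)phenyl]ethanone
Conditions: CuBr2 (2 equiv), EtOAc/CHCl3, reflux
Reagents that add atoms: CuBr2, [Cu+2].[Br-].[Br-]
Why: Side-chain α-bromination of an alkoxyacetophenone through its copper-bound enol, which avoids the ring bromination that free bromine would cause on the electron-rich arene.

Step 3
Reactants: 2 ethyl 3-[2,4-bis(benzyloxy)phenyl]-3-oxopropanoate; 3 2-bromo-1-[2,4-bis(benzyloxy)phenyl]ethanone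
Product: 5 ethyl 2,5-bis[2,4-bis(benzyloxy)phenyl]furan-3-carboxylate, via diketo ester 4 (not isolated)
Conditions: K2CO3, acetone, rt; then p-TsOH·H2O (cat.), toluene, 90 °C
Reagents that add atoms: none
Why: SN2 C-alkylation of the β-keto ester by the phenacyl bromide gives a 1,4-diketone whose Paal–Knorr cyclodehydration can engage only the two ketones, so the ester is placed unambiguously on C3 of the furan.

Step 4
Reactants: 5 ethyl 2,5-bis[2,4-bis(benzyloxy)phenyl]furan-3-carboxylate
Product: 6 2,5-bis[2,4-bis(benzyloxy)phenyl]-N-methoxy-N-methylfuran-3-carboxamide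
Conditions: MeNH(OMe)·HCl, iPrMgCl, THF, −20 to 0 °C
Reagents that add atoms: N,O-dimethylhydroxylamine hydrochloride, CNOC.Cl
Why: Direct ester-to-Weinreb-amide exchange with the chloromagnesium amide, a standard aminolysis that tolerates hindered aryl esters and benzyl ethers.

Step 5
Reactants: 6 2,5-bis[2,4-bis(benzyloxy)phenyl]-N-methoxy-N-methylfuran-3-carboxamide; 7 4-(benzyloxy)phenylmagnesium bromide
Product: 8 [2,5-bis[2,4-bis(benzyloxy)phenyl]furan-3-yl][4-(benzyloxy)phenyl]methanone
Conditions: THF, 0 °C to rt; then cold dilute aq. HCl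
Reagents that add atoms: none
Why: Weinreb ketone synthesis, in which the chelated tetrahedral adduct survives until work-up and so prevents a second addition.

Step 6
Reactants: 8 [2,5-bis[2,4-bis(benzyloxy)phenyl]furan-3-yl][4-(benzyloxy)phenyl]methanone
Product: 9 (S)-[2,5-bis[2,4-bis(benzyloxy)phenyl]furan-3-yl][4-(benzyloxy)phenyl]methanol
Conditions: H2 (8 atm), trans-RuCl2[(S)-xylbinap][(S)-daipen] (1 mol %), t-BuOK (cat.), iPrOH/toluene, 30 °C
Reagents that add atoms: none
Why: Noyori-type asymmetric hydrogenation of a diaryl ketone, in which the flanking 2-aryl group twists the furyl ring out of the carbonyl plane as an ortho substituent does in benzophenones, so the (S,S) catalyst is expected by that analogy to give the (S)-carbinol (sense to be verified by MTPA ester analysis; the mirror-image catalyst is equally available).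

Step 7
Reactants: 9 (S)-[2,5-bis[2,4-bis(benzyloxy)phenyl]furan-3-yl][4-(benzyloxy)phenyl]methanol
Product: 10 2,5-bis[2,4-bis(benzyloxy)phenyl]-3-[(S)-[4-(benzyloxy)phenyl](tert-butyldimethylsilyloxy)methyl]furan
Conditions: TBSOTf, 2,6-lutidine, CH2Cl2, −78 to 0 °C
Reagents that add atoms: tert-butyldimethylsilyl trifluoromethanesulfonate, CC(C)(C)[Si](C)(C)OS(=O)(=O)C(F)(F)F
Why: Standard silylation of a hindered secondary alcohol under cold, buffered conditions that do not ionise the doubly activated carbinol; the bulky silyl ether is a poor leaving group and later shields one alkene face.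

Step 8
Reactants: 10 2,5-bis[2,4-bis(benzyloxy)phenyl]-3-[(S)-[4-(benzyloxy)phenyl](tert-butyldimethylsilyloxy)methyl]furan
Product: 12 (2Z)-1,4-bis[2,4-bis(benzyloxy)phenyl]-2-[(S)-[4-(benzyloxy)phenyl](tert-butyldimethylsilyloxy)methyl]but-2-ene-1,4-dione, via furan endoperoxide 11 (not isolated)
Conditions: O2, tetraphenylporphyrin (cat.), visible light, CH2Cl2, −78 °C; then Me2S, −78 °C to rt
Reagents that add atoms: dioxygen, O=O
Why: [4+2] cycloaddition of singlet oxygen across C2/C5 of the electron-rich furan and reduction of the endoperoxide by Me2S unmask the ene-1,4-dione with the cis geometry imposed by the ring; benzyl and silyl ethers are inert.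

Step 9
Reactants: 13 (2S,5S)-hexane-2,5-diol
Product: 14 (2S,5S)-hexane-2,5-diyl dimethanesulfonate
Conditions: MsCl, Et3N, CH2Cl2, 0 °C
Reagents that add atoms: methanesulfonyl chloride, CS(=O)(=O)Cl
Why: O-Sulfonylation of both secondary alcohols, which touches no bond at the stereocentres.

Step 10
Reactants: 14 (2S,5S)-hexane-2,5-diyl dimethanesulfonate
Product: 15 (2R,5R)-2,5-dimethylthiolane
Conditions: Na2S·9H2O, DMSO, rt
Reagents that add atoms: sodium sulfide, [Na+].[Na+].[S-2]
Why: Double SN2 displacement by sulfide, each with inversion, converts the (S,S)-dimesylate into the C2-symmetric (R,R)-thiolane.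

Step 11
Reactants: 15 (2R,5R)-2,5-dimethylthiolane; 16 4-(benzyloxy)benzyl bromide
Product: 17 (2R,5R)-1-[4-(benzyloxy)benzyl]-2,5-dimethylthiolan-1-ium tetrafluoroborate
Conditions: NaBF4, CH2Cl2/H2O, rt
Reagents that add atoms: sodium tetrafluoroborate, [Na+].F[B-](F)(F)F
Why: S-Alkylation by the reactive benzylic bromide with anion exchange to non-nucleophilic tetrafluoroborate, which prevents reversal; the two faces of the C2-symmetric sulfide are equivalent, so one sulfonium salt results.

Step 12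
Reactants: 12 (2Z)-1,4-bis[2,4-bis(benzyloxy)phenyl]-2-[(S)-[4-(benzyloxy)phenyl](tert-butyldimethylsilyloxy)methyl]but-2-ene-1,4-dione; 17 (2R,5R)-1-[4-(benzyloxy)benzyl]-2,5-dimethylthiolan-1-ium tetrafluoroborate
Product: 20 [(2R,3R)-5-[2,4-bis(benzyloxy)phenyl]-2-[4-(benzyloxy)phenyl]-4-[(S)-[4-(benzyloxy)phenyl](tert-butyldimethylsilyloxy)methyl]-2,3-dihydrofuran-3-yl][2,4-bis(benzyloxy)phenyl]methanone, via sulfonium ylide 18 (not isolated), via anti betaine 19 (not isolated)
Conditions: Cs2CO3, MeCN/CH2Cl2, −20 °C to rt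
Reagents that add atoms: none
Why: Cs2CO3 converts 17 into benzylic ylide 18, which adds in conjugate fashion to C3, the unsubstituted alkene carbon β to the C5 carbonyl, to give the C5 enolate; rotation to the anti betaine 19 and backside displacement of the thiolane at C2 by the enolate oxygen then form O1–C2. This is the sulfonium ylide conjugate addition/O-alkylation ([4+1]) annulation known for enones and ortho-quinone methides, applied here to an ene-1,4-dione. The dihydrofuran ring closes by 5-exo-tet O-alkylation, favoured over 3-exo-tet C-alkylation because the latter would have to build a fully substituted cyclopropane carbon at C4. C2 is fixed by the ylide face that the C2-symmetric (2R,5R)-thiolane leaves open (predicted (R) by analogy with the sense of epoxidations mediated by this sulfide, the inversion at C2 included), and C3 is fixed relative to C2 by the anti betaine, which gives the trans and also more stable arrangement. The step needs site selectivity, secured because C4 is fully substituted and only the C5 enolate oxygen can reach C2, and face selectivity at C3, which is reagent-controlled and assumed to be matched with the (S)-silyloxy centre; the silyl ether is too poor a leaving group for E1cB loss from the enolate.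

Step 13
Reactants: 20 [(2R,3R)-5-[2,4-bis(benzyloxy)phenyl]-2-[4-(benzyloxy)phenyl]-4-[(S)-[4-(benzyloxy)phenyl](tert-butyldimethylsilyloxy)methyl]-2,3-dihydrofuran-3-yl][2,4-bis(benzyloxy)phenyl]methanone
Product: 21 [(2R,3R,4S,5R)-5-[2,4-bis(benzyloxy)phenyl]-2-[4-(benzyloxy)phenyl]-4-[(R)-[4-(benzyloxy)phenyl](tert-butyldimethylsilyloxy)methyl]oxolan-3-yl][2,4-bis(benzyloxy)phenyl]methanone
Conditions: H2 (4 atm), 5% Rh/Al2O3, EtOAc, rt
Reagents that add atoms: none
Why: Heterogeneous syn-hydrogenation of the enol ether on rhodium, which saturates vinylic and allylic ethers with little C–O hydrogenolysis and spares aryl benzyl ethers; both hydrogens should add to the face opposite the C3 aroyl group and the silyloxy group (held on that same face in the rotamer that minimises A(1,3) strain with the C5 aryl group), which sets C4 and C5 with the 3,4-cis and 4,5-cis relationships.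

Step 14
Reactants: 21 [(2R,3R,4S,5R)-5-[2,4-bis(benzyloxy)phenyl]-2-[4-(benzyloxy)phenyl]-4-[(R)-[4-(benzyloxy)phenyl](tert-butyldimethylsilyloxy)methyl]oxolan-3-yl][2,4-bis(benzyloxy)phenyl]methanone
Product: 22 [(2R,3R,4R,5R)-5-[2,4-bis(benzyloxy)phenyl]-2-[4-(benzyloxy)phenyl]-4-[(R)-[4-(benzyloxy)phenyl](hydroxy)methyl]oxolan-3-yl][2,4-bis(benzyloxy)phenyl]methanone
Conditions: TBAF, AcOH, THF, 0 °C to rt
Reagents that add atoms: none
Why: Fluoride desilylation, buffered with acetic acid so that the β-alkoxy ketone can neither open by E1cB at C2–O1 nor epimerise at C3.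

Step 15
Reactants: 22 [(2R,3R,4R,5R)-5-[2,4-bis(benzyloxy)phenyl]-2-[4-(benzyloxy)phenyl]-4-[(R)-[4-(benzyloxy)phenyl](hydroxy)methyl]oxolan-3-yl][2,4-bis(benzyloxy)phenyl]methanone
Product: 23 [(2R,3R,4R,5R)-5-(2,4-dihydroxyphenyl)-4-[(R)-hydroxy(4-hydroxyphenyl)methyl]-2-(4-hydroxyphenyl)oxolan-3-yl](2,4-dihydroxyphenyl)methanone
Conditions: H2 (1 atm), 10% Pd/C, EtOAc/MeOH, rt
Reagents that add atoms: none
Why: Hydrogenolysis of the five aryl benzyl ethers on palladium under neutral conditions is much faster than cleavage of the ring benzylic C–O bonds, the secondary benzylic alcohol or the aryl ketone, and releases the target without acid or base.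

Compound list
1 | 1-[2,4-bis(benzyloxy)phenyl]ethanone | CC(=O)c1ccc(OCc2ccccc2)cc1OCc1ccccc1 | starting material
2 | ethyl 3-[2,4-bis(benzyloxy)phenyl]-3-oxopropanoate | CCOC(=O)CC(=O)c1ccc(OCc2ccccc2)cc1OCc1ccccc1 | intermediate
3 | 2-bromo-1-[2,4-bis(benzyloxy)phenyl]ethanone | BrCC(=O)c1ccc(OCc2ccccc2)cc1OCc1ccccc1 | intermediate
4 | ethyl 2-[2,4-bis(benzyloxy)benzoyl]-4-[2,4-bis(benzyloxy)phenyl]-4-oxobutanoate (racemic, not isolated) | CCOC(=O)C(CC(=O)c1ccc(OCc2ccccc2)cc1OCc1ccccc1)C(=O)c1ccc(OCc2ccccc2)cc1OCc1ccccc1 | intermediate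
5 | ethyl 2,5-bis[2,4-bis(benzyloxy)phenyl]furan-3-carboxylate | CCOC(=O)c1cc(-c2ccc(OCc3ccccc3)cc2OCc2ccccc2)oc1-c1ccc(OCc2ccccc2)cc1OCc1ccccc1 | intermediate
6 | 2,5-bis[2,4-bis(benzyloxy)phenyl]-N-methoxy-N-methylfuran-3-carboxamide | CON(C)C(=O)c1cc(-c2ccc(OCc3ccccc3)cc2OCc2ccccc2)oc1-c1ccc(OCc2ccccc2)cc1OCc1ccccc1 | intermediate
7 | 4-(benzyloxy)phenylmagnesium bromide | Br[Mg]c1ccc(OCc2ccccc2)cc1 | starting material
8 | [2,5-bis[2,4-bis(benzyloxy)phenyl]furan-3-yl][4-(benzyloxy)phenyl]methanone | O=C(c1ccc(OCc2ccccc2)cc1)c1cc(-c2ccc(OCc3ccccc3)cc2OCc2ccccc2)oc1-c1ccc(OCc2ccccc2)cc1OCc1ccccc1 | intermediate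
9 | (S)-[2,5-bis[2,4-bis(benzyloxy)phenyl]furan-3-yl][4-(benzyloxy)phenyl]methanol | o1c(-c2ccc(OCc3ccccc3)cc2OCc2ccccc2)cc([C@@H](O)c2ccc(OCc3ccccc3)cc2)c1-c1ccc(OCc2ccccc2)cc1OCc1ccccc1 | intermediate
10 | 2,5-bis[2,4-bis(benzyloxy)phenyl]-3-[(S)-[4-(benzyloxy)phenyl](tert-butyldimethylsilyloxy)methyl]furan | o1c(-c2ccc(OCc3ccccc3)cc2OCc2ccccc2)cc([C@@H](O[Si](C)(C)C(C)(C)C)c2ccc(OCc3ccccc3)cc2)c1-c1ccc(OCc2ccccc2)cc1OCc1ccccc1 | intermediate
11 | 1,4-bis[2,4-bis(benzyloxy)phenyl]-5-[(S)-[4-(benzyloxy)phenyl](tert-butyldimethylsilyloxy)methyl]-2,3,7-trioxabicyclo[2.2.1]hept-5-ene (both bridgehead diastereomers, not isolated) | O1OC2(c3ccc(OCc4ccccc4)cc3OCc3ccccc3)C=C([C@@H](O[Si](C)(C)C(C)(C)C)c3ccc(OCc4ccccc4)cc3)C1(c1ccc(OCc3ccccc3)cc1OCc1ccccc1)O2 | intermediate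
12 | (2Z)-1,4-bis[2,4-bis(benzyloxy)phenyl]-2-[(S)-[4-(benzyloxy)phenyl](tert-butyldimethylsilyloxy)methyl]but-2-ene-1,4-dione | O=C(c1ccc(OCc2ccccc2)cc1OCc1ccccc1)/C=C(\C(=O)c1ccc(OCc2ccccc2)cc1OCc1ccccc1)[C@@H](O[Si](C)(C)C(C)(C)C)c1ccc(OCc2ccccc2)cc1 | intermediate
13 | (2S,5S)-hexane-2,5-diol | C[C@H](O)CC[C@H](C)O | starting material
14 | (2S,5S)-hexane-2,5-diyl dimethanesulfonate | C[C@H](OS(C)(=O)=O)CC[C@H](C)OS(C)(=O)=O | intermediate
15 | (2R,5R)-2,5-dimethylthiolane | C[C@@H]1CC[C@@H](C)S1 | intermediate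
16 | 4-(benzyloxy)benzyl bromide | BrCc1ccc(OCc2ccccc2)cc1 | starting material
17 | (2R,5R)-1-[4-(benzyloxy)benzyl]-2,5-dimethylthiolan-1-ium tetrafluoroborate | C[C@@H]1CC[C@@H](C)[S+]1Cc1ccc(OCc2ccccc2)cc1.F[B-](F)(F)F | intermediate
18 | [4-(benzyloxy)phenyl][(2R,5R)-2,5-dimethylthiolan-1-ium-1-yl]methanide (sulfonium ylide, not isolated) | C[C@@H]1CC[C@@H](C)[S+]1[CH-]c1ccc(OCc2ccccc2)cc1 | intermediate
19 | anti betaine: C5 enolate bearing the (2R,5R)-2,5-dimethylthiolanium group on C2 (not isolated) | [O-]/C(c1ccc(OCc2ccccc2)cc1OCc1ccccc1)=C(/[C@@H](O[Si](C)(C)C(C)(C)C)c1ccc(OCc2ccccc2)cc1)[C@@H](C(=O)c1ccc(OCc2ccccc2)cc1OCc1ccccc1)[C@@H](c1ccc(OCc2ccccc2)cc1)[S+]1[C@H](C)CC[C@H]1C | intermediate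
20 | [(2R,3R)-5-[2,4-bis(benzyloxy)phenyl]-2-[4-(benzyloxy)phenyl]-4-[(S)-[4-(benzyloxy)phenyl](tert-butyldimethylsilyloxy)methyl]-2,3-dihydrofuran-3-yl][2,4-bis(benzyloxy)phenyl]methanone | O=C(c1ccc(OCc2ccccc2)cc1OCc1ccccc1)[C@@H]1C([C@@H](O[Si](C)(C)C(C)(C)C)c2ccc(OCc3ccccc3)cc2)=C(c2ccc(OCc3ccccc3)cc2OCc2ccccc2)O[C@H]1c1ccc(OCc2ccccc2)cc1 | intermediate
21 | [(2R,3R,4S,5R)-5-[2,4-bis(benzyloxy)phenyl]-2-[4-(benzyloxy)phenyl]-4-[(R)-[4-(benzyloxy)phenyl](tert-butyldimethylsilyloxy)methyl]oxolan-3-yl][2,4-bis(benzyloxy)phenyl]methanone | O=C(c1ccc(OCc2ccccc2)cc1OCc1ccccc1)[C@@H]1[C@H]([C@@H](O[Si](C)(C)C(C)(C)C)c2ccc(OCc3ccccc3)cc2)[C@H](c2ccc(OCc3ccccc3)cc2OCc2ccccc2)O[C@H]1c1ccc(OCc2ccccc2)cc1 | intermediate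
22 | [(2R,3R,4R,5R)-5-[2,4-bis(benzyloxy)phenyl]-2-[4-(benzyloxy)phenyl]-4-[(R)-[4-(benzyloxy)phenyl](hydroxy)methyl]oxolan-3-yl][2,4-bis(benzyloxy)phenyl]methanone | O=C(c1ccc(OCc2ccccc2)cc1OCc1ccccc1)[C@@H]1[C@H]([C@@H](O)c2ccc(OCc3ccccc3)cc2)[C@H](c2ccc(OCc3ccccc3)cc2OCc2ccccc2)O[C@H]1c1ccc(OCc2ccccc2)cc1 | intermediate
23 | [(2R,3R,4R,5R)-5-(2,4-dihydroxyphenyl)-4-[(R)-hydroxy(4-hydroxyphenyl)methyl]-2-(4-hydroxyphenyl)oxolan-3-yl](2,4-dihydroxyphenyl)methanone | O=C(c1ccc(O)cc1O)[C@@H]1[C@H]([C@@H](O)c2ccc(O)cc2)[C@H](c2ccc(O)cc2O)O[C@H]1c1ccc(O)cc1 | target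

Total step count: 15.
Longest linear sequence: 11 steps (steps 1, 3, 4, 5, 6, 7, 8, 12, 13, 14, 15).

Steps most likely to fail

Step 12. The betaine may close through carbon to a cyclopropane instead of through oxygen. Facial control may also be weak if the sulfide and the resident silyloxy centre oppose each other, and the base may remove the γ-hydrogen at the silyloxy carbon. The fallback builds the same two bonds by aldol chemistry and sets out from 12. Transfer hydrogenation of the doubly activated alkene with Hantzsch ester (toluene, 80 °C) should give the saturated 1,4-bis[2,4-bis(benzyloxy)phenyl]-2-[(R)-[4-(benzyloxy)phenyl](tert-butyldimethylsilyloxy)methyl]butane-1,4-dione F1; its C4 epimers are of no consequence because C4 becomes trigonal again. Enolisation at C3, the only α-methylene, with Ipc2BOTf and iPr2NEt gives the Z boron enolate, with the reagent enantiomer chosen to match the resident centre. Its syn aldol addition to 4-(benzyloxy)benzaldehyde forms C2–C3 and gives the hydroxy diketone F2; a syn aldol maps onto the 2,3-trans ring. The C2 hydroxyl of F2 adds to the C5 ketone to give the cyclic hemiketal F3. Dehydration with PPTS (cat.) and 4 Å sieves in benzene gives the C4=C5 enol ether, and the route is rejoined at 20.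

Step 13. Saturation of the hindered tetrasubstituted enol ether may be slow or incomplete, hydrogen may be delivered from the aroyl-bearing face, or the allylic C–O bond may be hydrogenolysed on long exposure. The fallback sets out from 20 and replaces surface hydrogenation by radical hydrogen-atom-transfer hydrogenation (Mn(dpm)3 cat., PhSiH3, t-BuOOH, iPrOH, rt). The metal hydride should transfer a hydrogen atom to C4 from the open face, and the resulting C5 benzylic α-oxy radical should be reduced anti to the new C4 substituent. The conditions are neutral and leave benzyl and silyl ethers untouched. No new compound is made on this way (F0), and the route is rejoined at 21.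

Step 6. Enantioselectivity may be low, or turnover sluggish, because the ketone is hindered and deactivated as a vinylogous ester. The fallback sets out from 6 and makes the carbinol by C–C bond formation instead of reduction. LiAlH4 (THF, −40 °C) should reduce the Weinreb amide to 2,5-bis[2,4-bis(benzyloxy)phenyl]furan-3-carbaldehyde F4. Catalytic enantioselective aryl transfer then adds the arylzinc species made from 4-(benzyloxy)phenylboronic acid and Et2Zn, under a chiral amino alcohol ligand such as 3-exo-morpholinoisoborneol, with the ligand enantiomer chosen for the (S)-product. The route is rejoined at 9.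

Further compounds
F1 | step 12 | 1,4-bis[2,4-bis(benzyloxy)phenyl]-2-[(R)-[4-(benzyloxy)phenyl](tert-butyldimethylsilyloxy)methyl]butane-1,4-dione (C2 epimers) | O=C(c1ccc(OCc2ccccc2)cc1OCc1ccccc1)CC(C(=O)c1ccc(OCc2ccccc2)cc1OCc1ccccc1)[C@@H](O[Si](C)(C)C(C)(C)C)c1ccc(OCc2ccccc2)cc1
F2 | step 12 | (2R)-1,4-bis[2,4-bis(benzyloxy)phenyl]-2-[(R)-[4-(benzyloxy)phenyl](hydroxy)methyl]-3-[(R)-[4-(benzyloxy)phenyl](tert-butyldimethylsilyloxy)methyl]butane-1,4-dione (syn aldol adduct, C3 epimers) | O=C(c1ccc(OCc2ccccc2)cc1OCc1ccccc1)[C@@H]([C@@H](O)c1ccc(OCc2ccccc2)cc1)C(C(=O)c1ccc(OCc2ccccc2)cc1OCc1ccccc1)[C@@H](O[Si](C)(C)C(C)(C)C)c1ccc(OCc2ccccc2)cc1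
F3 | step 12 | [(2R,3R)-5-[2,4-bis(benzyloxy)phenyl]-2-[4-(benzyloxy)phenyl]-4-[(R)-[4-(benzyloxy)phenyl](tert-butyldimethylsilyloxy)methyl]-5-hydroxyoxolan-3-yl][2,4-bis(benzyloxy)phenyl]methanone (cyclic hemiketal, C4 and C5 epimers) | O=C(c1ccc(OCc2ccccc2)cc1OCc1ccccc1)[C@@H]1C([C@@H](O[Si](C)(C)C(C)(C)C)c2ccc(OCc3ccccc3)cc2)C(O)(c2ccc(OCc3ccccc3)cc2OCc2ccccc2)O[C@H]1c1ccc(OCc2ccccc2)cc1
F0 | step 13 | none | none
F4 | step 6 | 2,5-bis[2,4-bis(benzyloxy)phenyl]furan-3-carbaldehyde | O=Cc1cc(-c2ccc(OCc3ccccc3)cc2OCc2ccccc2)oc1-c1ccc(OCc2ccccc2)cc1OCc1ccccc1
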